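Reckoned with Z at its charge and D at saturation, the growth constant of E in the south-east flask is larger than the decay constant of L there by a factor of 16.3, and I built my reckoning on that ratio.

| setting | south-east | south | north |
|---|---|---|---|
| Z | 2.0 M | 2.0 M | 2.0 M |
| X | 76 mM (held) | 76 mM (held) | 76 mM (held) |
| temperature | 40 °C | 70 °C | 100 °C |
| time | 6.0 min | 6.0 min | 6.0 min |

    Z + D + E → L + 2 E (k1 = 0.46 M⁻² s⁻¹, Ea1 = 36.0 kJ mol⁻¹)
    Z + D → L + E (k2 = 5.0 × 10⁻⁴ M⁻¹ s⁻¹, Ea2 = 85.0 kJ mol⁻¹)
    L → Q (k3 = 0.023 s⁻¹, Ea3 = 86.0 kJ mol⁻¹)
    X ⇌ D, rate k4*(csat - [D]) (k4 = 0.36 s⁻¹, csat = 76 mM)
    (constants at 70 °C)

* the best flask by share of L in all that became L or Q; "all alike" if 1.5 percentage points covers them all (south-east / south / north / all alike)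
* share of L in all that became L or Q, south-east
* share of L in all that became L or Q, south
* share of L in all that became L or Q, north

- at the start none of D is dissolved
- constants are those at 70 °C; use the activation energies for any other temperature

The first step makes E from E, so while Z and D stay near their levels, E grows in a pseudo-first-order way, with a growth constant, per unit of E, equal to the first step's constant times Z times D. L is made in step with E and decays at its own constant. When a product is made at an exponentially growing rate and leaks by a first-order step, and both constants hold fixed, the amount kept stands to the amount leaked as growth constant to decay constant, so time drops out. I call this the growth-to-decay ratio.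

I turned the temperature first. With Z at its charge and D at saturation, the ratio was 16.3 at 40 °C, 3.04 at 70 °C and 0.743 at 100 °C, so it is higher in the cold.

Then I turned the time, since the ratio holds while growth lasts. The second step seeds E, and by my estimate a seed growing at 1.25 min⁻¹ in south-east reaches the charge of Z after 7.32 min, later than the asked time. So I took south-east as still growing, and its share as 94.2 %.

In south the same estimate put the seed at the charge of Z after 1.79 min. In north it gave 0.530 min, but even at its fastest crossing, with D at zero, X needs 1.22 min to deliver one D for each Z charged. After the later of these times, I let L simply decay, at 1.4 min⁻¹ in south and 15.6 min⁻¹ in north. That gave 0.226 % for south and <0.001 % for north, with south-east the best.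

The forecast, which called the reaction “autocatalytic in E and capped by gas transfer”, gave 93 %, 1.3 % and 0 % with south-east best, and its south figure is higher than mine.

The simulation gave 93.3 %, 1.26 % and 0 %, with south-east best. In south-east, while the first step ran, L stood to Q as 17.8 at 3.00 min, with Z at 99.6 % and D at 0.0755 M, against my 16.3 for the charge of Z and saturated D, and as 14.0 at 6.00 min, with Z at 87.0 % and D at 0.0651 M. In south, Z went from 24.6 % to 0 % between those times while L fell from 28.4 % to 1.26 %, and north held 0 % Z and 0 % L by 3.00 min. South-east left until 60.0 min had Z at 0 % and a share of 1.85 %.

The rate constants are invented.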